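## Retrosynthetic overview

1. Numbering used here: C1 lactone carbonyl, C2H2, C3 (ring-fusion CH bearing the peroxide), C4 (ring-fusion carbon bearing the methyl group and the lactone oxygen), C5H2, C6 (quaternary peroxide carbon); the target is (3S,4S,6S), with ring A the γ-lactone and ring B the 1,2-dioxane.
2. Enabling feature: C4, shared by rings A and B, carries the lactone oxygen and is therefore a masked ketone next to the peroxide-bearing C3, while C6 is a tertiary peroxide carbon; ring B is thus the [4+2] adduct of a C4-cation/peroxide-oxygen 1,4-dipole and a 1,1-disubstituted alkene C5=C6.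
3. Key disconnection: C4–C5 and O–C6 (with the lactone C4–O bond formed in the same pot) lead back to the open-chain γ-keto acid 7 and the diene 10.
4. C3 is set first by an amine-catalysed asymmetric conjugate peroxidation of enal 3; the tert-butyl group protects the peroxide and is expelled in the key step, and C3 then directs C4 (cis ring fusion) and C6.
5. Ring order: ring A then ring B, both in the key operation; the acid-sensitive E,E-phenyldiene is added last, by cross-metathesis and Suzuki–Miyaura coupling on a terminal vinyl handle.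

Key step: step 6

Remark: the sense of induction in step 2 is assigned from the usual model for this catalyst class (attack anti to the diaryl(silyloxy)methyl group); the enantiomeric catalyst would be used if the ketal substituent reversed it.

## Route

Step 1
Reactants: 1 2-methyl-2-vinyl-1,3-dioxolane; 2 (E)-but-2-enal
Product: 3 (E)-3-(2-methyl-1,3-dioxolan-2-yl)prop-2-enal
Conditions: Hoveyda–Grubbs second-generation catalyst (3 mol %), 2 (4 equiv), CH2Cl2, 40 °C
Reagents that add atoms: none
Why: Olefin cross-metathesis of a hindered monosubstituted alkene (quaternary allylic carbon, slow to homodimerise) with an excess of an enal should give the E-enal under thermodynamic control; no stereocenter is formed.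

Step 2
Reactants: 3 (E)-3-(2-methyl-1,3-dioxolan-2-yl)prop-2-enal; 4 tert-butyl hydroperoxide
Product: 5 (3S)-3-(tert-butylperoxy)-3-(2-methyl-1,3-dioxolan-2-yl)propanal
Conditions: (S)-2-[diphenyl(trimethylsilyloxy)methyl]pyrrolidine (10 mol %), PhCO2H (10 mol %), 4 (anhydrous, in decane, 1.5 equiv), toluene, −20 °C
Reagents that add atoms: none
Why: Iminium-catalysed asymmetric conjugate peroxidation of an enal (oxa-Michael addition of a hydroperoxide), in which the E-iminium ion exposes the Si face of the β-carbon anti to the diphenyl(silyloxy)methyl group and should set (3S), while the acid co-catalyst at low temperature should protonate the peroxy-enamine before it closes to the epoxide.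

Step 3
Reactants: 5 (3S)-3-(tert-butylperoxy)-3-(2-methyl-1,3-dioxolan-2-yl)propanal
Product: 6 (3S)-3-(tert-butylperoxy)-3-(2-methyl-1,3-dioxolan-2-yl)propanoic acid
Conditions: NaClO2, NaH2PO4, 2-methylbut-2-ene, t-BuOH/H2O, 0 °C
Reagents that add atoms: sodium chlorite, [Na+].[O-]Cl=O
Why: Pinnick oxidation is selective for the aldehyde and, being non-basic, should leave the dialkyl peroxide, the ketal and the C3 stereocenter (no retro-oxa-Michael) untouched.

Step 4
Reactants: 6 (3S)-3-(tert-butylperoxy)-3-(2-methyl-1,3-dioxolan-2-yl)propanoic acid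
Product: 7 (3S)-3-(tert-butylperoxy)-4-oxopentanoic acid (in equilibrium with its cyclic hydroxy-lactone tautomer)
Conditions: 1 M HCl, THF, 23 °C, short reaction time
Reagents that add atoms: water, O
Why: Acid-catalysed ketal hydrolysis, assisted by the neighbouring carboxyl group, should unveil the methyl ketone under conditions too mild for enolisation towards C3 or for cleavage of the tert-butyl peroxide.

Step 5
Reactants: 8 7-bromohept-1-ene; 9 (2-methylprop-2-en-1-yl)magnesium chloride
Product: 10 2-methyldeca-1,9-diene
Conditions: Li2CuCl4 (3 mol %), THF, 0 → 23 °C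
Reagents that add atoms: none
Why: Copper-catalysed Kochi-type coupling of an allylic Grignard reagent with a primary alkyl bromide is a reliable sp3–sp3 bond formation; no stereocenter is formed.

Step 6
Reactants: 7 (3S)-3-(tert-butylperoxy)-4-oxopentanoic acid; 10 2-methyldeca-1,9-diene
Product: 14 (3S,4aS,7aS)-3,4a-dimethyl-3-(oct-7-en-1-yl)tetrahydro-3H-furo[3,2-c][1,2]dioxin-6(4H)-one, via O-silyl lactol 11 (not isolated), via lactone oxocarbenium ion 12 (not isolated), via tertiary carbocation 13 (not isolated)
Conditions: Me3SiOTf (2.5 equiv), 2,6-di-tert-butyl-4-methylpyridine (2.2 equiv), 10 (3 equiv), CH2Cl2, −78 → −30 °C; aq. NaHCO3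
Reagents that add atoms: none
Why: Proposed new method: Me3SiOTf should convert keto acid 7 into the cyclic O-silyl lactol 11 (5-exo-trig addition of the carboxyl oxygen to the C4 carbonyl, which closes ring A) and ionise it to the lactone oxocarbenium ion 12, whose C4 is attacked by the CH2 terminus of the 1,1-disubstituted alkene of 10 (Prins-type, Markovnikov), after which the tertiary C6 cation 13 is captured by the distal peroxide oxygen in a six-membered closure with both former alkene carbons in ring B and the peroxonium ion loses its tert-butyl group as 2-methylpropene, a formal [4+2] annulation of a C4/O 1,4-dipole with the alkene. The closest known reaction types are the Lewis acid-mediated [3+2] annulation of peroxycarbenium ions with alkenes to 1,2-dioxolanes (carbocation capture by a peroxide oxygen), the Lewis acid-mediated conversion of 1,2-dioxetanes and carbonyl compounds into 1,2,4-trioxanes through β-peroxy oxocarbenium ions, the dealkylative cyclisation of unsaturated tert-butyl peroxides, and the Hosomi–Sakurai allylation of γ-keto acids through the same acyloxycarbenium ions. C4 is controlled by the C3 peroxide, because only the adduct with the new C4–C5 bond cis to the peroxide can close (a trans-fused bicycle is out of reach) and the addition to 12 is reversible, so the cis ring fusion (4S) follows from (3S). C6 is set in a chair-like closure with the lactone oxygen axial on C4, in which the long chain should take the equatorial site and the methyl group the axial site syn to that oxygen, giving (6S); this is the weakest control element, and the C6 epimer is the expected by-product to be removed by chromatography. The step also needs selectivity for the 1,1-disubstituted over the monosubstituted alkene of 10, which the much higher nucleophilicity of the former secures, and cation capture in competition with proton loss, which the intramolecular six-membered delivery should favour.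

Step 7
Reactants: 14 (3S,4aS,7aS)-3,4a-dimethyl-3-(oct-7-en-1-yl)tetrahydro-3H-furo[3,2-c][1,2]dioxin-6(4H)-one; 15 2-ethenyl-4,4,5,5-tetramethyl-1,3,2-dioxaborolane
Product: 16 (3S,4aS,7aS)-3,4a-dimethyl-3-[(E)-8-(4,4,5,5-tetramethyl-1,3,2-dioxaborolan-2-yl)oct-7-en-1-yl]tetrahydro-3H-furo[3,2-c][1,2]dioxin-6(4H)-one
Conditions: second-generation Grubbs catalyst (5 mol %), 15 (3 equiv), CH2Cl2, 40 °C
Reagents that add atoms: none
Why: Olefin cross-metathesis of a terminal alkene with a vinylboronic ester is reliably E-selective and neutral, and ruthenium alkylidenes tolerate dialkyl peroxides and lactones, so the ring stereocenters are not touched.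

Step 8
Reactants: 16 (3S,4aS,7aS)-3,4a-dimethyl-3-[(E)-8-(4,4,5,5-tetramethyl-1,3,2-dioxaborolan-2-yl)oct-7-en-1-yl]tetrahydro-3H-furo[3,2-c][1,2]dioxin-6(4H)-one; 17 (E)-(2-bromoethenyl)benzene
Product: 18 plakortolide R, (3S,4aS,7aS)-3,4a-dimethyl-3-[(7E,9E)-10-phenyldeca-7,9-dien-1-yl]tetrahydro-3H-furo[3,2-c][1,2]dioxin-6(4H)-one
Conditions: Pd(OAc)2 (5 mol %), 2-dicyclohexylphosphino-2',6'-dimethoxybiphenyl (10 mol %), K3PO4, THF/H2O, 23 °C
Reagents that add atoms: none
Why: Suzuki–Miyaura coupling of an E-alkenylboronate with an E-alkenyl bromide proceeds with retention of both double-bond geometries and should give the E,E-diene under weakly basic conditions at room temperature that spare the β-peroxy lactone.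

## Compound list

1 | 2-methyl-2-vinyl-1,3-dioxolane | CC1(C=C)OCCO1 | starting material
2 | (E)-but-2-enal | C/C=C/C=O | starting material
3 | (E)-3-(2-methyl-1,3-dioxolan-2-yl)prop-2-enal | CC1(/C=C/C=O)OCCO1 | intermediate
4 | tert-butyl hydroperoxide | CC(C)(C)OO | starting material
5 | (3S)-3-(tert-butylperoxy)-3-(2-methyl-1,3-dioxolan-2-yl)propanal | O=CC[C@@H](C1(C)OCCO1)OOC(C)(C)C | intermediate
6 | (3S)-3-(tert-butylperoxy)-3-(2-methyl-1,3-dioxolan-2-yl)propanoic acid | OC(=O)C[C@@H](C1(C)OCCO1)OOC(C)(C)C | intermediate
7 | (3S)-3-(tert-butylperoxy)-4-oxopentanoic acid | OC(=O)C[C@@H](C(C)=O)OOC(C)(C)C | intermediate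
8 | 7-bromohept-1-ene | BrCCCCCC=C | starting material
9 | (2-methylprop-2-en-1-yl)magnesium chloride | C=C(C)C[Mg]Cl | starting material
10 | 2-methyldeca-1,9-diene | C=C(C)CCCCCCC=C | intermediate
11 | (4S)-4-(tert-butylperoxy)-5-methyl-5-(trimethylsilyloxy)oxolan-2-one, O-silyl lactol, both C5 epimers | CC1(O[Si](C)(C)C)OC(=O)C[C@@H]1OOC(C)(C)C | intermediate (not isolated)
12 | (3S)-3-(tert-butylperoxy)-2-methyl-5-oxo-4,5-dihydro-3H-furan-1-ium, lactone oxocarbenium ion | CC1=[O+]C(=O)C[C@@H]1OOC(C)(C)C | intermediate (not isolated)
13 | tertiary carbocation at C6 of the (4S,5S)-lactone adduct | C[C+](CCCCCCC=C)C[C@]1(C)OC(=O)C[C@@H]1OOC(C)(C)C | intermediate (not isolated)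
14 | (3S,4aS,7aS)-3,4a-dimethyl-3-(oct-7-en-1-yl)tetrahydro-3H-furo[3,2-c][1,2]dioxin-6(4H)-one | C[C@]1(CCCCCCC=C)C[C@]2(C)OC(=O)C[C@@H]2OO1 | intermediate
15 | 2-ethenyl-4,4,5,5-tetramethyl-1,3,2-dioxaborolane | C=CB1OC(C)(C)C(C)(C)O1 | starting material
16 | (3S,4aS,7aS)-3,4a-dimethyl-3-[(E)-8-(4,4,5,5-tetramethyl-1,3,2-dioxaborolan-2-yl)oct-7-en-1-yl]tetrahydro-3H-furo[3,2-c][1,2]dioxin-6(4H)-one | C[C@]1(CCCCCC/C=C/B3OC(C)(C)C(C)(C)O3)C[C@]2(C)OC(=O)C[C@@H]2OO1 | intermediate
17 | (E)-(2-bromoethenyl)benzene | Br/C=C/c1ccccc1 | starting material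
18 | plakortolide R | C[C@]1(CCCCCC/C=C/C=C/c2ccccc2)C[C@]2(C)OC(=O)C[C@@H]2OO1 | target

## Step count and risks

Total steps: 8. Longest linear sequence: 7 steps (1 → 3 → 5 → 6 → 7 → 14 → 16 → 18); step 5 is the only step off the main line.

Step 6 (key step): the C6 carbocation may lose a proton to give olefinic lactones faster than the hindered tert-butyl-bearing peroxide oxygen captures it, C3 may lose integrity through deprotonation of the oxocarbenium ion, and facial discrimination between methyl and chain at C6 may be low. The fallback is stepwise, uses known reaction types, sets out from 7 and 8 and comes back at 14. Bromide 8 is converted with Mg in THF into hept-6-en-1-ylmagnesium bromide F1, which is coupled (Li2CuCl4 cat.) with commercial 3-chloro-2-[(trimethylsilyl)methyl]prop-1-ene to give the allylsilane trimethyl(2-methylidenedec-9-en-1-yl)silane F2. Hosomi–Sakurai allylation of keto acid 7 with F2 (BF3·OEt2, CH2Cl2, −78 °C) makes the C4–C5 bond irreversibly through loss of silicon and should give (4S,5S)-4-(tert-butylperoxy)-5-methyl-5-(2-methylidenedec-9-en-1-yl)oxolan-2-one F3; the isomer with the allyl group cis to the peroxide is the one carried on. Dealkylative iodoperoxidation with N-iodosuccinimide (CH2Cl2, 0 °C, dark) should close the dioxane through the iodonium ion, with loss of the tert-butyl group, to (3S,4aS,7aS)-3-(iodomethyl)-4a-methyl-3-(oct-7-en-1-yl)tetrahydro-3H-furo[3,2-c][1,2]dioxin-6(4H)-one F4. Reduction with Bu3SnH at high concentration (Et3B, air, 0 °C) then turns the iodomethyl group into the C6 methyl group of 14. This fallback does not improve the C6 selectivity; the C6 epimer is separated at F4 or at 14.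

Step 2: addition to the hindered β-carbon may be slow, the peroxy-enamine may give too little enantiofacial discrimination, or reversible oxa-Michael addition may erode the enantiomeric purity. The fallback replaces catalyst control by classical resolution, sets out from 3 and 4 and comes back at 6. Conjugate peroxidation of 3 with 4 under achiral amine catalysis (pyrrolidine, PhCO2H, toluene) gives racemic 3-(tert-butylperoxy)-3-(2-methyl-1,3-dioxolan-2-yl)propanal F5. Pinnick oxidation gives racemic 3-(tert-butylperoxy)-3-(2-methyl-1,3-dioxolan-2-yl)propanoic acid F6. Crystallisation with 1-phenylethylamine, using the enantiomer that forms the less soluble salt with the (3S) acid, gives the diastereomerically pure 1-phenylethylammonium (3S)-3-(tert-butylperoxy)-3-(2-methyl-1,3-dioxolan-2-yl)propanoate F7, and cold dilute HCl then releases 6.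

Step 8: the aqueous base may open the β-peroxy lactone by β-elimination (retro-oxa-Michael), or palladium may cleave the O–O bond during the coupling. The fallback builds the diene by olefination, sets out from 14 and comes back at 18. Ozonolysis of the terminal alkene of 14 (O3, CH2Cl2, −78 °C; Me2S) gives 7-[(3S,4aS,7aS)-3,4a-dimethyl-6-oxohexahydro-3H-furo[3,2-c][1,2]dioxin-3-yl]heptanal F8. Wittig reaction with pre-formed cinnamylidenetriphenylphosphorane (from cinnamyltriphenylphosphonium chloride and NaN(SiMe3)2, THF, −78 °C; a weakly basic ylide) gives the target together with its (7Z,9E)-isomer, (3S,4aS,7aS)-3,4a-dimethyl-3-[(7Z,9E)-10-phenyldeca-7,9-dien-1-yl]tetrahydro-3H-furo[3,2-c][1,2]dioxin-6(4H)-one F9. Iodine-catalysed isomerisation (I2 cat., hexane, daylight) should convert F9 into 18.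

Further compounds
F1 | step 6 | hept-6-en-1-ylmagnesium bromide | C=CCCCCC[Mg]Br
F2 | step 6 | trimethyl(2-methylidenedec-9-en-1-yl)silane | C=C(C[Si](C)(C)C)CCCCCCC=C
F3 | step 6 | (4S,5S)-4-(tert-butylperoxy)-5-methyl-5-(2-methylidenedec-9-en-1-yl)oxolan-2-one | C=C(CCCCCCC=C)C[C@]1(C)OC(=O)C[C@@H]1OOC(C)(C)C
F4 | step 6 | (3S,4aS,7aS)-3-(iodomethyl)-4a-methyl-3-(oct-7-en-1-yl)tetrahydro-3H-furo[3,2-c][1,2]dioxin-6(4H)-one | IC[C@]1(CCCCCCC=C)C[C@]2(C)OC(=O)C[C@@H]2OO1
F5 | step 2 | racemic 3-(tert-butylperoxy)-3-(2-methyl-1,3-dioxolan-2-yl)propanal | O=CCC(C1(C)OCCO1)OOC(C)(C)C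
F6 | step 2 | racemic 3-(tert-butylperoxy)-3-(2-methyl-1,3-dioxolan-2-yl)propanoic acid | OC(=O)CC(C1(C)OCCO1)OOC(C)(C)C
F7 | step 2 | 1-phenylethylammonium (3S)-3-(tert-butylperoxy)-3-(2-methyl-1,3-dioxolan-2-yl)propanoate (the structure does not show the hand of the amine) | CC([NH3+])c1ccccc1.[O-]C(=O)C[C@@H](C1(C)OCCO1)OOC(C)(C)C
F8 | step 8 | 7-[(3S,4aS,7aS)-3,4a-dimethyl-6-oxohexahydro-3H-furo[3,2-c][1,2]dioxin-3-yl]heptanal | C[C@]1(CCCCCCC=O)C[C@]2(C)OC(=O)C[C@@H]2OO1
F9 | step 8 | (3S,4aS,7aS)-3,4a-dimethyl-3-[(7Z,9E)-10-phenyldeca-7,9-dien-1-yl]tetrahydro-3H-furo[3,2-c][1,2]dioxin-6(4H)-one | C[C@]1(CCCCCC/C=C\C=C\c2ccccc2)C[C@]2(C)OC(=O)C[C@@H]2OO1
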